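## The problem

Target 18 is an acyclic 8-O-4' neolignan. Its two syringyl-type C6–C3 units share no ring and are joined by one bond only, the alkyl aryl ether from C8 to the phenolic oxygen of ring B. That oxygen lies between two methoxy groups, so it is a hindered and only moderately acidic nucleophile.

There are three stereocenters: C7 (S), C8 (R) next to it (the erythro pair), and C8' (S) in the dihydroxypropyl chain on ring B. C7 and C8 are neighbours and either can direct the other. C8' is insulated from both by ring B, so it must arrive with its configuration already in place.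

The fragile points are:
- the C7 carbinol, which ionises through a quinone methide once the ring A phenol is free and through a benzylic cation in acid (epimerisation or loss of the oxygen);
- the two electron-rich arenes, which exclude strong oxidants late in the route;
- the C8 hydrogen, which becomes acidic whenever C7 is a carbonyl and C8 already bears the aryloxy group;
- the product itself, a polar pentaol, which should be released in a clean last step.

What makes the plan possible is the three-carbon unit C7–C8–C9. C8 carries the ether oxygen to ring B (the 4-alkyl-2,6-dimethoxyphenoxy ring) and is bonded to the oxygenated C9, which is the pattern of C2 and C3 of glyceric acid. C7, the carbinol on ring A (the 4-hydroxy-3,5-dimethoxyphenyl ring), corresponds to the carboxyl carbon. At the aldehyde level C7 can accept ring A as an aryl-metal, and C8 then decides which face is attacked.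

## Retrosynthesis

**18 ⇒ 17 ⇒ 16 (O–benzyl and O–silicon bonds).** The phenol of ring A and the two hydroxyls at C8' and C9' are masked as benzyl ethers, and the C9 hydroxyl as a triisopropylsilyl ether. Benzyl groups leave by neutral hydrogenolysis, which is the mildest treatment for the p-hydroxybenzylic carbinol; an acetonide on the C8'/C9' diol would need acid at the end and was rejected. The silyl ether is removed one step earlier, in 16 ⇒ 17, so the pentaol appears only in the last step. The forward steps must leave C7 alone.

**16 ⇒ 12 + 13 (the ring A C1–C7 bond, via 14 and 15).** This is the key disconnection. Cutting C7–C8 instead would mean an aldol between an aryloxyacetate and an aromatic aldehyde, which creates two stereocenters at once with no internal control. Cutting the C7–O bond is treated under the alternatives. The C1–C7 cut removes one stereocenter and a whole arene, leaving aldehyde 12 with a single controlling center at C8 and the simple bromide 13. The forward reaction must add an aryl group to an epimerisable α-aryloxy aldehyde with anti (Felkin) selectivity and without enolisation. That is why aryllithium 14 is tamed as aryltitanium 15 and C9 carries a bulky, non-chelating silyl ether.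

**12 ⇒ 11 ⇒ 7 + 10 (aldehyde from ester; the C8–O4' ether bond).** The aldehyde is taken back to methyl ester 11 so that the ether is made while C8 is flanked by an ester. Displacement at C8 of a later intermediate, next to the C7 carbinol or through a C7–C8 epoxide, would favour attack at the benzylic carbon. An α-hydroxy ester is the most reliable substrate for Mitsunobu inversion by a phenol. The cut gives phenol 7 and hydroxy ester 10, each with one stereocenter. The forward reaction must invert cleanly, so 10 has to be the (S) enantiomer to give (R) at C8, and the partial reduction of 11 to 12 must stop at the aldehyde.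

**10 ⇒ 9 ⇒ 8 (O–silicon bond; acetonide).** Hydroxy ester 10 is glycerate 9 silylated at the primary oxygen, and 9 is the commercial acetonide 8 without its ketal. No C–O bond at the stereocenter is touched, so the configuration of 8 is that of 10. The forward steps need only primary-over-secondary selectivity in the silylation.

**7 ⇒ 6 ⇒ 5 ⇒ 2 + 3 (phenol unmasking, benzyl ether, the ring B C1'–C7' bond, via 4), and 2 ⇒ 1.** The aryl–CH2 bond is cut so that C8' comes from the commercial epoxide 3, opened at its unsubstituted carbon by Grignard reagent 4 under copper catalysis. An asymmetric dihydroxylation of a terminal allyl arene would put the enantiopurity of C8' at risk; the epoxide does not. The ring B phenol must be masked by a group that survives magnesium and strong base and leaves without disturbing benzyl ethers. A methoxymethyl ether does this, so bromide 2 comes from phenol 1.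

**13 ⇒ 1 (O–benzyl bond).** The ring A bromide is the benzyl ether of the same commercial phenol 1, so one purchased arene supplies both rings.

## Roads not taken

**Alternative 1:** The cut is the O–C4' bond, with ring B traced back to a non-aromatic carbocycle. In the forward sense Rh2(OAc)4 would decompose diazo dione A1, and the rhodium carbenoid would insert into the free C8 hydroxyl of the silylene-protected erythro triol A2 to give the 2-alkoxy-1,3-dione A3. Dehydrogenation and double O-methylation would then convert the dione into the 2,6-dimethoxyphenyl ether.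
- Merits: the C8–O bond of the alcohol is never broken, so C8 cannot invert or epimerise during ether formation. No hindered phenol has to act as a nucleophile and no α-aryloxy aldehyde is handled. In these respects it is safer than the chosen plan.
- Weak points: ring B, bought complete in 1, has to be built as a 5-substituted dione, diazotised, aromatised by an oxidation in the presence of the electron-rich ring A and a benzylic silyl ether, and methylated twice. The key step creates no stereocenter, so the erythro C7/C8 pair in A2 must be made separately. A syn-dihydroxylation of the readily available E-alkene would give the threo pair, so an inversion or a Z-alkene is needed.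
- Comparison: the chosen plan sets one ether-forming step on an α-hydroxy ester and a key step that also creates C7 against this longer sequence.

**Alternative 2:** The cut is the C7–O bond. In the forward sense Ag2O would oxidise the 7-deoxy phenol A4 to the p-quinone methide A5, and water would add at C7 as ring A rearomatises, giving the erythro diol A6.
- Merits: the route is biomimetic, needs no protecting group on the ring A phenol, introduces the sensitive benzylic carbinol last, and has no carbonyl next to C8 at any stage. In protecting-group economy it is better than the chosen plan.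
- Weak points: the stereochemistry rests on the smallest possible nucleophile adding to a planar electrophile whose only bias is the adjacent C8, and the reagent offers no means of tuning it. The addition is reversible through the same quinone methide, so the kinetic ratio can drift. A5 can also lose the C8 hydrogen to give a conjugated enol ether, or be trapped by hydroxyl groups of other molecules.
- Comparison: the chosen plan pays with a benzyl group on ring A and an organometallic step. In return it has a bulky nucleophile, an ordered transition state, and a second, independent way to the same carbinol by ketone reduction.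

**Alternative 3:** The cut is at C8–H and C9–O, so C8 is made last from an enol ether. In the forward sense the aryl mandelate A7, made by acylating phenol 7, would be methylenated with Cp2TiMe2 to the 1-aryloxyvinyl compound A8. 9-BBN and then NaBO3 would give the C9 alcohol A9, with the C7 silyl ether directing the new C8 center.
- Merits: the hindered ring B oxygen is attached by acylation, the easiest bond to make to such a phenol, with no substitution at a stereocenter. Boron reliably goes to the terminal carbon of an enol ether. In the ease of the C–O bond formation it is better than the chosen plan.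
- Weak points: C7 would have to come from an enantiopure 4-benzyloxy-3,5-dimethoxymandelic acid, which needs its own asymmetric synthesis. A7 is an activated aryl ester with an acidic benzylic hydrogen, so C7 is at risk during acylation and methylenation. The β-aryloxy organoborane formed in the key step can eliminate the ring B phenoxide before it is oxidised. The sense of 1,2-induction for an alkene carrying an aryloxy group is less secure than for the alkyl-substituted cases.
- Comparison: both plans rely on 1,2-induction. The chosen plan has two commercial chiral building blocks and an inducing center, C8, that is fixed as a configurationally defined ether before it has to direct.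

Key step: step 10

Assumption: the commercial epoxide 3 and acetonide 8 are taken to be of high enantiomeric purity, since no later step can upgrade C8' or C8. Locants follow neolignan usage (C7–C9 on ring A, C7'–C9' on ring B, O-4' for the ring B ether oxygen).

## Route

Step 1
Reactants: 1 4-bromo-2,6-dimethoxyphenol
Product: 2 5-bromo-1,3-dimethoxy-2-(methoxymethoxy)benzene
Conditions: NaH, MOMCl, THF–DMF, 0 °C to rt
Reagents that add atoms: chloromethyl methyl ether (MOMCl), COCCl
Why: Williamson-type O-alkylation of the sodium phenoxide by a very reactive chloromethyl ether; the methoxymethyl acetal survives magnesium and the basic benzylation and is later removed by acid that leaves benzyl ethers alone.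

Step 2
Reactants: 2 5-bromo-1,3-dimethoxy-2-(methoxymethoxy)benzene; 3 (S)-benzyl glycidyl ether
Product: 5 (S)-1-(benzyloxy)-3-[3,5-dimethoxy-4-(methoxymethoxy)phenyl]propan-2-ol, via arylmagnesium bromide 4 (not isolated)
Conditions: Mg, THF, 50 °C; then CuI (10 mol %), 3, THF, −30 to 0 °C; aq. NH4Cl
Reagents that add atoms: none
Why: Grignard formation followed by copper-catalysed epoxide opening, in which the arylcopper species attacks the unsubstituted epoxide carbon in SN2 fashion; the C8' center of 3 is not involved in bond making, so its (S) configuration passes unchanged into 5.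

Step 3
Reactants: 5 (S)-1-(benzyloxy)-3-[3,5-dimethoxy-4-(methoxymethoxy)phenyl]propan-2-ol
Product: 6 5-[(S)-2,3-bis(benzyloxy)propyl]-1,3-dimethoxy-2-(methoxymethoxy)benzene
Conditions: NaH, BnBr, Bu4NI (cat.), THF–DMF, 0 °C to rt
Reagents that add atoms: benzyl bromide, BrCc1ccccc1
Why: Williamson ether synthesis on the secondary alkoxide with iodide catalysis; the C–O bond at C8' is not broken and the aryl acetal is inert to base.

Step 4
Reactants: 6 5-[(S)-2,3-bis(benzyloxy)propyl]-1,3-dimethoxy-2-(methoxymethoxy)benzene
Product: 7 4-[(S)-2,3-bis(benzyloxy)propyl]-2,6-dimethoxyphenol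
Conditions: HCl (cat.), MeOH, 40 °C
Reagents that add atoms: none
Why: Acid-catalysed acetal exchange transfers the methoxymethyl group to methanol; alkyl benzyl ethers and aryl methyl ethers do not react with dilute methanolic HCl, and the large excess of methanol intercepts the oxocarbenium ion before it can attack the arene.

Step 5
Reactants: 8 methyl (S)-2,2-dimethyl-1,3-dioxolane-4-carboxylate
Product: 9 methyl (S)-2,3-dihydroxypropanoate
Conditions: Dowex 50W-X8 (H+ form), MeOH–H2O (9:1), rt
Reagents that add atoms: none
Why: Acid-catalysed ketal hydrolysis on a sulfonic acid resin; no bond at the stereocenter is broken, and the mild heterogeneous acid leaves the methyl ester and the α-hydrogen alone.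

Step 6
Reactants: 9 methyl (S)-2,3-dihydroxypropanoate
Product: 10 methyl (S)-2-hydroxy-3-[(triisopropylsilyl)oxy]propanoate
Conditions: TIPSCl, imidazole, CH2Cl2, 0 °C
Reagents that add atoms: triisopropylsilyl chloride (TIPSCl), CC(C)[Si](Cl)(C(C)C)C(C)C
Why: Selective silylation of the primary hydroxyl; the bulky silyl chloride discriminates against the secondary hydroxyl, which is also deactivated by the adjacent ester.

Step 7
Reactants: 7 4-[(S)-2,3-bis(benzyloxy)propyl]-2,6-dimethoxyphenol; 10 methyl (S)-2-hydroxy-3-[(triisopropylsilyl)oxy]propanoate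
Product: 11 methyl (R)-2-{4-[(S)-2,3-bis(benzyloxy)propyl]-2,6-dimethoxyphenoxy}-3-[(triisopropylsilyl)oxy]propanoate
Conditions: PPh3, DIAD, THF, 0 °C to rt
Reagents that add atoms: none
Why: Mitsunobu reaction; the α-hydroxy ester is activated as its alkoxyphosphonium salt and displaced by the phenoxide in an SN2 step that the neighbouring carbonyl accelerates, so the (S) alcohol gives the (R) ether, which is C8 of the target, with inversion.

Step 8
Reactants: 11 methyl (R)-2-{4-[(S)-2,3-bis(benzyloxy)propyl]-2,6-dimethoxyphenoxy}-3-[(triisopropylsilyl)oxy]propanoate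
Product: 12 (R)-2-{4-[(S)-2,3-bis(benzyloxy)propyl]-2,6-dimethoxyphenoxy}-3-[(triisopropylsilyl)oxy]propanal
Conditions: iBu2AlH, CH2Cl2, −78 °C; MeOH, then aq. potassium sodium tartrate
Reagents that add atoms: none
Why: Partial reduction of an α-alkoxy ester by iBu2AlH; the tetrahedral aluminium hemiacetal is stabilised by the α-oxygen at −78 °C and releases the aldehyde only on work-up, and the cold, non-basic quench protects C8, after which the aldehyde is used at once.

Step 9
Reactants: 1 4-bromo-2,6-dimethoxyphenol
Product: 13 2-(benzyloxy)-5-bromo-1,3-dimethoxybenzene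
Conditions: BnBr, K2CO3, DMF, rt
Reagents that add atoms: benzyl bromide, BrCc1ccccc1
Why: Williamson ether synthesis; the benzyl ether withstands bromine–lithium exchange and leaves in the final hydrogenolysis together with the other benzyl groups.

Step 10
Reactants: 12 (R)-2-{4-[(S)-2,3-bis(benzyloxy)propyl]-2,6-dimethoxyphenoxy}-3-[(triisopropylsilyl)oxy]propanal; 13 2-(benzyloxy)-5-bromo-1,3-dimethoxybenzene
Product: 16 (1S,2R)-1-[4-(benzyloxy)-3,5-dimethoxyphenyl]-2-{4-[(S)-2,3-bis(benzyloxy)propyl]-2,6-dimethoxyphenoxy}-3-[(triisopropylsilyl)oxy]propan-1-ol, via aryllithium 14 (not isolated), via aryltitanium triisopropoxide 15 (not isolated)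
Conditions: 13, n-BuLi, THF, −78 °C; ClTi(OiPr)3, −78 to −40 °C; then 12, THF, −78 to 0 °C; aq. NH4Cl
Reagents that add atoms: none
Why: Bromine–lithium exchange turns 13 into aryllithium 14, and ClTi(OiPr)3 converts it into the monoaryltitanium triisopropoxide 15, which transfers its aryl group to the aldehyde carbon through a four-centre transition state and so forms the C1–C7 bond and the C7 carbinol in one event. The closest known reaction type is the non-chelation-controlled addition of organotitanium triisopropoxides to α-alkoxy aldehydes. No ring is closed. The new stereocenter C7 is controlled by the existing C8 center through the polar Felkin–Anh arrangement: the C8–OAr bond stands perpendicular to the carbonyl plane and anti to the incoming aryl group, which then passes the C8 hydrogen and not the CH2OSi group, giving the anti (erythro) 7S,8R pair. The step needs diastereoface selectivity at the carbonyl and chemoselectivity for addition over enolisation of the α-aryloxy aldehyde. The first is secured by the absence of a chelate, because the titanium carries three isopropoxide ligands and is a poor Lewis acid, the silyl ether oxygen is shielded, and the ring B ether oxygen is flanked by two methoxy groups. The second is secured by the low basicity of the aryltitanium compared with the aryllithium.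

Step 11
Reactants: 16 (1S,2R)-1-[4-(benzyloxy)-3,5-dimethoxyphenyl]-2-{4-[(S)-2,3-bis(benzyloxy)propyl]-2,6-dimethoxyphenoxy}-3-[(triisopropylsilyl)oxy]propan-1-ol
Product: 17 (1S,2R)-1-[4-(benzyloxy)-3,5-dimethoxyphenyl]-2-{4-[(S)-2,3-bis(benzyloxy)propyl]-2,6-dimethoxyphenoxy}propane-1,3-diol
Conditions: Bu4NF, THF, 0 °C to rt
Reagents that add atoms: none
Why: Fluoride-induced cleavage of the silyl ether, driven by the strength of the Si–F bond; benzyl ethers and all three stereocenters are untouched, and the still lipophilic diol can be purified before the final step.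

Step 12
Reactants: 17 (1S,2R)-1-[4-(benzyloxy)-3,5-dimethoxyphenyl]-2-{4-[(S)-2,3-bis(benzyloxy)propyl]-2,6-dimethoxyphenoxy}propane-1,3-diol
Product: 18 (1S,2R)-2-{4-[(S)-2,3-dihydroxypropyl]-2,6-dimethoxyphenoxy}-1-(4-hydroxy-3,5-dimethoxyphenyl)propane-1,3-diol
Conditions: H2 (1 atm), Pd/C (10%), EtOAc–EtOH, rt
Reagents that add atoms: none
Why: Catalytic hydrogenolysis of the one aryl and two alkyl benzyl ethers under neutral conditions; without acid the benzylic C7–OH bond is not activated, no stereocenter is touched, and the pentaol should be obtained by filtration and evaporation.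

## Compound list

1 | 4-bromo-2,6-dimethoxyphenol | COc1cc(Br)cc(OC)c1O | starting material
2 | 5-bromo-1,3-dimethoxy-2-(methoxymethoxy)benzene | COCOc1c(OC)cc(Br)cc1OC | intermediate
3 | (S)-benzyl glycidyl ether, (S)-2-[(benzyloxy)methyl]oxirane | C(OCc1ccccc1)[C@@H]1CO1 | starting material
4 | [3,5-dimethoxy-4-(methoxymethoxy)phenyl]magnesium bromide | COCOc1c(OC)cc([Mg]Br)cc1OC | intermediate
5 | (S)-1-(benzyloxy)-3-[3,5-dimethoxy-4-(methoxymethoxy)phenyl]propan-2-ol | COCOc1c(OC)cc(C[C@H](O)COCc2ccccc2)cc1OC | intermediate
6 | 5-[(S)-2,3-bis(benzyloxy)propyl]-1,3-dimethoxy-2-(methoxymethoxy)benzene | COCOc1c(OC)cc(C[C@H](OCc2ccccc2)COCc2ccccc2)cc1OC | intermediate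
7 | 4-[(S)-2,3-bis(benzyloxy)propyl]-2,6-dimethoxyphenol | COc1cc(C[C@H](OCc2ccccc2)COCc2ccccc2)cc(OC)c1O | intermediate
8 | methyl (S)-2,2-dimethyl-1,3-dioxolane-4-carboxylate | COC(=O)[C@@H]1COC(C)(C)O1 | starting material
9 | methyl (S)-2,3-dihydroxypropanoate | COC(=O)[C@@H](O)CO | intermediate
10 | methyl (S)-2-hydroxy-3-[(triisopropylsilyl)oxy]propanoate | COC(=O)[C@@H](O)CO[Si](C(C)C)(C(C)C)C(C)C | intermediate
11 | methyl (R)-2-{4-[(S)-2,3-bis(benzyloxy)propyl]-2,6-dimethoxyphenoxy}-3-[(triisopropylsilyl)oxy]propanoate | COC(=O)[C@@H](CO[Si](C(C)C)(C(C)C)C(C)C)Oc1c(OC)cc(C[C@H](OCc2ccccc2)COCc2ccccc2)cc1OC | intermediate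
12 | (R)-2-{4-[(S)-2,3-bis(benzyloxy)propyl]-2,6-dimethoxyphenoxy}-3-[(triisopropylsilyl)oxy]propanal | O=C[C@@H](CO[Si](C(C)C)(C(C)C)C(C)C)Oc1c(OC)cc(C[C@H](OCc2ccccc2)COCc2ccccc2)cc1OC | intermediate
13 | 2-(benzyloxy)-5-bromo-1,3-dimethoxybenzene | COc1cc(Br)cc(OC)c1OCc1ccccc1 | intermediate
14 | [4-(benzyloxy)-3,5-dimethoxyphenyl]lithium | [Li]c1cc(OC)c(OCc2ccccc2)c(OC)c1 | intermediate
15 | [4-(benzyloxy)-3,5-dimethoxyphenyl]tri(propan-2-yloxy)titanium | CC(C)O[Ti](OC(C)C)(OC(C)C)c1cc(OC)c(OCc2ccccc2)c(OC)c1 | intermediate
16 | (1S,2R)-1-[4-(benzyloxy)-3,5-dimethoxyphenyl]-2-{4-[(S)-2,3-bis(benzyloxy)propyl]-2,6-dimethoxyphenoxy}-3-[(triisopropylsilyl)oxy]propan-1-ol | COc1cc([C@H](O)[C@@H](CO[Si](C(C)C)(C(C)C)C(C)C)Oc2c(OC)cc(C[C@H](OCc3ccccc3)COCc3ccccc3)cc2OC)cc(OC)c1OCc1ccccc1 | intermediate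
17 | (1S,2R)-1-[4-(benzyloxy)-3,5-dimethoxyphenyl]-2-{4-[(S)-2,3-bis(benzyloxy)propyl]-2,6-dimethoxyphenoxy}propane-1,3-diol | COc1cc([C@H](O)[C@@H](CO)Oc2c(OC)cc(C[C@H](OCc3ccccc3)COCc3ccccc3)cc2OC)cc(OC)c1OCc1ccccc1 | intermediate
18 | (1S,2R)-2-{4-[(S)-2,3-dihydroxypropyl]-2,6-dimethoxyphenoxy}-1-(4-hydroxy-3,5-dimethoxyphenyl)propane-1,3-diol | COc1cc([C@H](O)[C@@H](CO)Oc2c(OC)cc(C[C@H](O)CO)cc2OC)cc(OC)c1O | target

## Step count and risks

Total step count: 12. Longest linear sequence: 9 steps (steps 1, 2, 3, 4, 7, 8, 10, 11, 12).

**Step 10 (key step).** The main danger is poor facial selectivity: a transition state in which titanium or residual lithium bridges the carbonyl oxygen and the ring B ether or methoxy oxygens would compete with the open Felkin–Anh arrangement and lead toward the threo isomer. Enolisation of the aldehyde before addition would also erode the C8 configuration. The fallback sets out from ester 11 and returns at 16. The ester is converted with MeNH(OMe)·HCl and iPrMgCl in THF at −20 °C into the Weinreb amide (R)-2-{4-[(S)-2,3-bis(benzyloxy)propyl]-2,6-dimethoxyphenoxy}-N-methoxy-N-methyl-3-[(triisopropylsilyl)oxy]propanamide F1. Aryllithium 14 at −78 °C then forms the same C1–C7 bond and gives the aryl ketone (R)-1-[4-(benzyloxy)-3,5-dimethoxyphenyl]-2-{4-[(S)-2,3-bis(benzyloxy)propyl]-2,6-dimethoxyphenoxy}-3-[(triisopropylsilyl)oxy]propan-1-one F2. Reduction with Zn(BH4)2 in Et2O is expected to proceed through a zinc chelate between the ketone and the C8 ether oxygen, with hydride entering from the side of the C8 hydrogen. By the cyclic Cram model this gives the same anti (erythro) alcohol 16, so the stereocenter is then set by reduction and no longer by C–C bond formation.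

**Step 7.** The displacement may be slow or fail because the 2,6-dimethoxyphenol is hindered and only moderately acidic, so the activated alcohol is consumed by the reduced azodicarboxylate or by elimination instead. The fallback sets out from 10 and returns at 11. Tf2O and 2,6-lutidine in CH2Cl2 at −78 °C give the triflate methyl (S)-3-[(triisopropylsilyl)oxy]-2-{[(trifluoromethyl)sulfonyl]oxy}propanoate F3. The preformed potassium phenoxide of 7 (K2CO3, MeCN, 0 °C to rt) displaces it in a plain SN2 reaction with the same inversion.

**Step 8.** Over-reduction to the primary alcohol and loss of C8 configuration during work-up or storage of the aldehyde are the likely failures. The fallback sets out from 11 and returns at 12. Excess iBu2AlH (−78 to 0 °C) reduces the ester fully to the alcohol (S)-2-{4-[(S)-2,3-bis(benzyloxy)propyl]-2,6-dimethoxyphenoxy}-3-[(triisopropylsilyl)oxy]propan-1-ol F4. Dess–Martin periodinane buffered with NaHCO3 in CH2Cl2 then oxidises it to 12. The non-basic conditions matter twice: they spare the α-hydrogen of the aldehyde, and they prevent silyl migration between the two primary oxygens of F4, which would invert C8.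

**Step 12.** Over-reduction with loss of the benzylic C7 oxygen may occur, because the secondary alkyl benzyl ether at C8' is the slowest to cleave and forces longer exposure of the electron-rich benzylic carbinol to the catalyst. The fallback sets out from 16 and returns at 18, bypassing 17. TBSOTf and 2,6-lutidine give the C7 silyl ether tert-butyl{(1S,2R)-1-[4-(benzyloxy)-3,5-dimethoxyphenyl]-2-{4-[(S)-2,3-bis(benzyloxy)propyl]-2,6-dimethoxyphenoxy}-3-[(triisopropylsilyl)oxy]propoxy}dimethylsilane F5. Hydrogenolysis over Pd/C in EtOAc, with the benzylic oxygen now shielded by a bulky silyl group, gives 4-[(1S,2R)-1-[(tert-butyldimethylsilyl)oxy]-2-{4-[(S)-2,3-dihydroxypropyl]-2,6-dimethoxyphenoxy}-3-[(triisopropylsilyl)oxy]propyl]-2,6-dimethoxyphenol F6. Bu4NF buffered with AcOH in THF then removes both silyl groups.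

## Further compounds

F1 | step 10 | (R)-2-{4-[(S)-2,3-bis(benzyloxy)propyl]-2,6-dimethoxyphenoxy}-N-methoxy-N-methyl-3-[(triisopropylsilyl)oxy]propanamide | CON(C)C(=O)[C@@H](CO[Si](C(C)C)(C(C)C)C(C)C)Oc1c(OC)cc(C[C@H](OCc2ccccc2)COCc2ccccc2)cc1OC
F2 | step 10 | (R)-1-[4-(benzyloxy)-3,5-dimethoxyphenyl]-2-{4-[(S)-2,3-bis(benzyloxy)propyl]-2,6-dimethoxyphenoxy}-3-[(triisopropylsilyl)oxy]propan-1-one | COc1cc(C(=O)[C@@H](CO[Si](C(C)C)(C(C)C)C(C)C)Oc2c(OC)cc(C[C@H](OCc3ccccc3)COCc3ccccc3)cc2OC)cc(OC)c1OCc1ccccc1
F3 | step 7 | methyl (S)-3-[(triisopropylsilyl)oxy]-2-{[(trifluoromethyl)sulfonyl]oxy}propanoate | COC(=O)[C@@H](OS(=O)(=O)C(F)(F)F)CO[Si](C(C)C)(C(C)C)C(C)C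
F4 | step 8 | (S)-2-{4-[(S)-2,3-bis(benzyloxy)propyl]-2,6-dimethoxyphenoxy}-3-[(triisopropylsilyl)oxy]propan-1-ol | OC[C@@H](CO[Si](C(C)C)(C(C)C)C(C)C)Oc1c(OC)cc(C[C@H](OCc2ccccc2)COCc2ccccc2)cc1OC
F5 | step 12 | tert-butyl{(1S,2R)-1-[4-(benzyloxy)-3,5-dimethoxyphenyl]-2-{4-[(S)-2,3-bis(benzyloxy)propyl]-2,6-dimethoxyphenoxy}-3-[(triisopropylsilyl)oxy]propoxy}dimethylsilane | COc1cc([C@H](O[Si](C)(C)C(C)(C)C)[C@@H](CO[Si](C(C)C)(C(C)C)C(C)C)Oc2c(OC)cc(C[C@H](OCc3ccccc3)COCc3ccccc3)cc2OC)cc(OC)c1OCc1ccccc1
F6 | step 12 | 4-[(1S,2R)-1-[(tert-butyldimethylsilyl)oxy]-2-{4-[(S)-2,3-dihydroxypropyl]-2,6-dimethoxyphenoxy}-3-[(triisopropylsilyl)oxy]propyl]-2,6-dimethoxyphenol | COc1cc([C@H](O[Si](C)(C)C(C)(C)C)[C@@H](CO[Si](C(C)C)(C(C)C)C(C)C)Oc2c(OC)cc(C[C@H](O)CO)cc2OC)cc(OC)c1O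
A1 | alternative 1 | 2-diazo-5-{[(S)-2,2-dimethyl-1,3-dioxolan-4-yl]methyl}cyclohexane-1,3-dione | [N-]=[N+]=C1C(=O)CC(C[C@H]2COC(C)(C)O2)CC1=O
A2 | alternative 1 | (4S,5R)-4-[4-(benzyloxy)-3,5-dimethoxyphenyl]-2,2-di-tert-butyl-1,3,2-dioxasilinan-5-ol | COc1cc([C@@H]2O[Si](C(C)(C)C)(C(C)(C)C)OC[C@H]2O)cc(OC)c1OCc1ccccc1
A3 | alternative 1 | 2-{[(4S,5R)-4-[4-(benzyloxy)-3,5-dimethoxyphenyl]-2,2-di-tert-butyl-1,3,2-dioxasilinan-5-yl]oxy}-5-{[(S)-2,2-dimethyl-1,3-dioxolan-4-yl]methyl}cyclohexane-1,3-dione | COc1cc([C@@H]2O[Si](C(C)(C)C)(C(C)(C)C)OC[C@H]2OC4C(=O)CC(C[C@H]3COC(C)(C)O3)CC4=O)cc(OC)c1OCc1ccccc1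
A4 | alternative 2 | 4-[(2S)-2-{4-[(2S)-2,3-bis(tert-butyldimethylsilyloxy)propyl]-2,6-dimethoxyphenoxy}-3-hydroxypropyl]-2,6-dimethoxyphenol | COc1cc(C[C@@H](CO)Oc2c(OC)cc(C[C@H](O[Si](C)(C)C(C)(C)C)CO[Si](C)(C)C(C)(C)C)cc2OC)cc(OC)c1O
A5 | alternative 2 | 4-[(2S)-2-{4-[(2S)-2,3-bis(tert-butyldimethylsilyloxy)propyl]-2,6-dimethoxyphenoxy}-3-hydroxypropylidene]-2,6-dimethoxycyclohexa-2,5-dien-1-one | COC1=CC(=C[C@@H](CO)Oc2c(OC)cc(C[C@H](O[Si](C)(C)C(C)(C)C)CO[Si](C)(C)C(C)(C)C)cc2OC)C=C(OC)C1=O
A6 | alternative 2 | (1S,2R)-2-{4-[(2S)-2,3-bis(tert-butyldimethylsilyloxy)propyl]-2,6-dimethoxyphenoxy}-1-(4-hydroxy-3,5-dimethoxyphenyl)propane-1,3-diol | COc1cc([C@H](O)[C@@H](CO)Oc2c(OC)cc(C[C@H](O[Si](C)(C)C(C)(C)C)CO[Si](C)(C)C(C)(C)C)cc2OC)cc(OC)c1O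
A7 | alternative 3 | 4-[(S)-2,3-bis(benzyloxy)propyl]-2,6-dimethoxyphenyl (S)-2-[4-(benzyloxy)-3,5-dimethoxyphenyl]-2-[(tert-butyldimethylsilyl)oxy]acetate | COc1cc([C@H](O[Si](C)(C)C(C)(C)C)C(=O)Oc2c(OC)cc(C[C@H](OCc3ccccc3)COCc3ccccc3)cc2OC)cc(OC)c1OCc1ccccc1
A8 | alternative 3 | tert-butyl({(1S)-1-[4-(benzyloxy)-3,5-dimethoxyphenyl]-2-{4-[(S)-2,3-bis(benzyloxy)propyl]-2,6-dimethoxyphenoxy}prop-2-en-1-yl}oxy)dimethylsilane | COc1cc([C@H](O[Si](C)(C)C(C)(C)C)C(=C)Oc2c(OC)cc(C[C@H](OCc3ccccc3)COCc3ccccc3)cc2OC)cc(OC)c1OCc1ccccc1
A9 | alternative 3 | (2R,3S)-3-[4-(benzyloxy)-3,5-dimethoxyphenyl]-2-{4-[(S)-2,3-bis(benzyloxy)propyl]-2,6-dimethoxyphenoxy}-3-[(tert-butyldimethylsilyl)oxy]propan-1-ol | COc1cc([C@H](O[Si](C)(C)C(C)(C)C)[C@@H](CO)Oc2c(OC)cc(C[C@H](OCc3ccccc3)COCc3ccccc3)cc2OC)cc(OC)c1OCc1ccccc1
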